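The two ArCH2–Ar bonds between the benzylic carbons and C4/C6 of the central bromophloroglucinol ring are the disconnection. The key step exploits two features: the hydroxyl para to each benzylic carbon on the outer dibromocatechol rings, which lets the benzylic alcohol lanosol ionise to a p-quinone methide, and the two equivalent, triply oxygen-activated CH positions of 2-bromophloroglucinol, whose third position is blocked by bromine. One acid-promoted, protecting-group-free double Friedel–Crafts alkylation should thus form both diarylmethane bonds in one flask, the second event joining the C7 benzyl unit to the monobenzylated C13 core, and deliver the achiral target directly from two simple bromophenols.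

Key step: step 5

Remark: the target has no stereogenic element (a mirror plane runs through C–Br and the opposite C–OH of the central ring), so no stereochemistry has to be set; 2-bromophloroglucinol is made in one step rather than assumed to be purchasable.

Step 1
Reactants: 1 5-bromovanillin (3-bromo-4-hydroxy-5-methoxybenzaldehyde)
Product: 2 2,3-dibromo-4-hydroxy-5-methoxybenzaldehyde
Conditions: Br2 (1.2 equiv), Fe powder (cat.), AcOH, rt
Reagents that add atoms: bromine, BrBr
Why: Electrophilic aromatic bromination, in which C2 of 1 (para to the methoxy group) is the more activated of the two free ring positions and should take the second bromine next to the first.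

Step 2
Reactants: 2 2,3-dibromo-4-hydroxy-5-methoxybenzaldehyde
Product: 3 2,3-dibromo-4,5-dihydroxybenzaldehyde
Conditions: BBr3 (3 equiv), CH2Cl2, −78 °C to rt; then H2O
Reagents that add atoms: none
Why: Lewis-acid aryl methyl ether cleavage (BBr3 demethylation), assisted by the neighbouring phenol borate, which should leave the aryl bromides untouched and return the aldehyde on aqueous work-up.

Step 3
Reactants: 3 2,3-dibromo-4,5-dihydroxybenzaldehyde
Product: 4 lanosol (2,3-dibromo-4,5-dihydroxybenzyl alcohol)
Conditions: NaBH4, THF/H2O, 0 °C; aq. NH4Cl to pH 6, extraction without alcohols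
Reagents that add atoms: none
Why: Borohydride 1,2-reduction of the aryl aldehyde, to which aryl bromides are inert; the cold, alcohol-free, near-neutral work-up should keep the p-hydroxybenzyl alcohol from ionising.

Step 4
Reactants: 5 phloroglucinol (benzene-1,3,5-triol)
Product: 6 2-bromophloroglucinol (2-bromobenzene-1,3,5-triol)
Conditions: NBS (1.0 equiv, slow addition), 5 (1.2 equiv), THF, −78 °C to 0 °C
Reagents that add atoms: N-bromosuccinimide, O=C1CCC(=O)N1Br
Why: Electrophilic aromatic bromination in which all three CH positions of 5 are equivalent, so only the degree of bromination must be controlled, by low temperature, slow addition of one equivalent and the slight deactivation by the first bromine.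

Step 5
Reactants: 4 lanosol (2.2 equiv, added in portions); 6 2-bromophloroglucinol (1.0 equiv)
Product: 9 vidalol B, via p-quinone methide 7 (not isolated), via monobenzyl triol 8 (not isolated)
Conditions: TsOH·H2O (10 mol %), HFIP, 40 °C, Ar
Reagents that add atoms: none
Why: Acid-assisted loss of water from the benzylic alcohol of 4, pushed by the para-hydroxyl, gives p-quinone methide 7, whose exocyclic CH2 is attacked in a 1,6-addition by the free ring carbon C4 of 6 and, after rearomatisation to monobenzyl triol 8, by the equivalent C6, so that the second event joins the C7 benzyl unit to the C13 monobenzylated core. The closest known reaction type is the Brønsted-acid/HFIP-promoted Friedel–Crafts benzylation of phloroglucinols with p-hydroxybenzyl alcohols via p-quinone methides. No ring is closed and no stereocentre is created, the product being achiral. The step needs C- over O-alkylation and attack by the core CH positions rather than by the catechol ring CH of a second lanosol unit; the far higher carbon nucleophilicity of positions ortho/para to three hydroxyls and the reversibility of O-benzylation and of attack at substituted carbons under acid should secure both. The bromine at C2 of 6 blocks the third position, so alkylation should stop at exactly two benzyl groups. Portionwise addition of 4 keeps 7 dilute and should suppress its self-condensation.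

Compound list
1 | 5-bromovanillin (3-bromo-4-hydroxy-5-methoxybenzaldehyde) | O=Cc1cc(Br)c(O)c(OC)c1 | starting material
2 | 2,3-dibromo-4-hydroxy-5-methoxybenzaldehyde | O=Cc1cc(OC)c(O)c(Br)c1Br | intermediate
3 | 2,3-dibromo-4,5-dihydroxybenzaldehyde | O=Cc1cc(O)c(O)c(Br)c1Br | intermediate
4 | lanosol (2,3-dibromo-4,5-dihydroxybenzyl alcohol) | OCc1cc(O)c(O)c(Br)c1Br | intermediate
5 | phloroglucinol (benzene-1,3,5-triol) | Oc1cc(O)cc(O)c1 | starting material
6 | 2-bromophloroglucinol (2-bromobenzene-1,3,5-triol) | Oc1cc(O)c(Br)c(O)c1 | intermediate
7 | p-quinone methide of lanosol (2,3-dibromo-6-hydroxy-4-methylidenecyclohexa-2,5-dien-1-one) | C=C1C=C(O)C(=O)C(Br)=C1Br | intermediate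
8 | monobenzyl triol (2-bromo-4-(2,3-dibromo-4,5-dihydroxybenzyl)benzene-1,3,5-triol) | Oc1cc(O)c(Cc2cc(O)c(O)c(Br)c2Br)c(O)c1Br | intermediate
9 | vidalol B (2-bromo-4,6-bis(2,3-dibromo-4,5-dihydroxybenzyl)benzene-1,3,5-triol) | Oc1cc(Cc2c(O)c(Br)c(O)c(Cc3cc(O)c(O)c(Br)c3Br)c2O)c(Br)c(Br)c1O | target

Total step count: 5
Longest linear sequence: 4 steps (steps 1, 2, 3 and 5); step 4 is a one-step side branch.

Steps most likely to fail

Step 5. The quinone methide may condense with itself, through the catechol ring or the hydroxyls of a second lanosol unit. The second alkylation may stall at the monobenzyl stage. The core bromine may be lost or may migrate under acid through the C-protonated keto tautomer of the bromophloroglucinol. The fallback masks all phenols as methyl ethers and sets out from 2. O-Methylation (MeI, K2CO3, DMF) should give 2,3-dibromo-4,5-dimethoxybenzaldehyde F1, and NaBH4 reduction (MeOH, 0 °C) the non-ionising (2,3-dibromo-4,5-dimethoxyphenyl)methanol F2. Two equivalents of F2 are then joined to purchased 1-bromo-2,4,6-trimethoxybenzene F3 by a Lewis-acid Friedel–Crafts benzylation (AlCl3, CH2Cl2, 0 °C) to give 2-bromo-4,6-bis(2,3-dibromo-4,5-dimethoxybenzyl)-1,3,5-trimethoxybenzene F4. Global demethylation with excess BBr3 (CH2Cl2, −78 °C to rt) comes back to the route at 9.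

Step 4. Bromination may not stop at one bromine, giving mixtures of mono-, di- and tribromide alongside oxidative degradation of the electron-rich triol, with a difficult separation. The fallback lowers the ring reactivity before bromination and sets out from 5. Peracetylation (Ac2O, pyridine) should give benzene-1,3,5-triyl triacetate F5. On this much less activated ring a single bromination (Br2, NaOAc, AcOH, rt to 50 °C) should stop cleanly at 2-bromobenzene-1,3,5-triyl triacetate F6. Acid methanolysis (HCl, MeOH, rt, Ar) returns to the route at 6.

Step 3. The product may ionise prematurely to the quinone methide during reduction or work-up, leading to over-reduction of the benzylic position, ether formation with solvent or oligomerisation on concentration. The fallback deliberately isolates the electrophile as its storable benzylic methyl ether and sets out from 3. Reduction with NaBH4 in MeOH at 0 °C is followed by acidification of the methanolic solution (HCl, rt), which should convert the crude alcohol into 3,4-dibromo-5-(methoxymethyl)benzene-1,2-diol F7. F7 is used in place of 4 under the conditions of step 5, where acid expels methanol and the route is rejoined at quinone methide 7.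

Further compounds
F1 | step 5 | 2,3-dibromo-4,5-dimethoxybenzaldehyde | O=Cc1cc(OC)c(OC)c(Br)c1Br
F2 | step 5 | (2,3-dibromo-4,5-dimethoxyphenyl)methanol | OCc1cc(OC)c(OC)c(Br)c1Br
F3 | step 5 | 1-bromo-2,4,6-trimethoxybenzene (purchased) | COc1cc(OC)c(Br)c(OC)c1
F4 | step 5 | 2-bromo-4,6-bis(2,3-dibromo-4,5-dimethoxybenzyl)-1,3,5-trimethoxybenzene | COc1cc(Cc2c(OC)c(Br)c(OC)c(Cc3cc(OC)c(OC)c(Br)c3Br)c2OC)c(Br)c(Br)c1OC
F5 | step 4 | benzene-1,3,5-triyl triacetate | CC(=O)Oc1cc(OC(C)=O)cc(OC(C)=O)c1
F6 | step 4 | 2-bromobenzene-1,3,5-triyl triacetate | CC(=O)Oc1cc(OC(C)=O)c(Br)c(OC(C)=O)c1
F7 | step 3 | 3,4-dibromo-5-(methoxymethyl)benzene-1,2-diol | COCc1cc(O)c(O)c(Br)c1Br
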